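A small charge of extra reagent, 10.0 % of the starting material charged, is the margin on which the next flask stands.

| setting | red | grey | green | alder | maple | birch |
|---|---|---|---|---|---|---|
| starting material | 0.40 M | 0.40 M | 0.40 M | 0.40 M | 0.40 M (fed, over 50 min) | 0.40 M |
| second substrate | 0.80 M | 0.40 M | 0.60 M | 0.800 M | 0.800 M | 0.800 M |
| reagent | 0.44 M | 0.44 M | 0.44 M | 0.440 M (fed, over 50 min) | 0.440 M | 0.440 M |
| free catalyst | 0.40 mM | 0.40 mM | 0.40 mM | 0.40 mM | 0.40 mM | 0.40 mM |
| impurity | 44 µM | 44 µM | 44 µM | 44 µM | 44 µM | 44 µM |
| remark | run made earlier | run made earlier | run made earlier | all else is in the flask from the start; the feed brings no volume worth counting | all else is in the flask from the start; the feed brings no volume worth counting | everything together at the start |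
| time |  |  |  | 80 min | 80 min | 80 min |

- red (time / min: target / %, starting material / %): 8.00: 29, 66; 15.0: 45, 56; 25.0: 58, 38; 30.0: 65, 34; 40.0: 72, 28; 50.0: 79, 24
- grey (time / min: target / %, starting material / %): 15.0: 56, 52; 30.0: 71, 26; 50.0: 83, 16; 60.0: 84, 11; 80.0: 89, 8; 90.0: 97, 7
- green (time / min: target / %, starting material / %): 8.00: 32, 69; 12.0: 44, 61; 20.0: 55, 45; 40.0: 78, 26; 60.0: 84, 20; 90.0: 91, 14

(readings scatter by 2 percentage points)

- the numbers in the tables scatter with a standard deviation of 2 percentage points
- a reading or a percentage of target counts all its forms, free or not

- which flask leads in amount of target, in percent of the starting material charged ("all alike" within 1.5 percentage points) (alder / maple / birch / all alike)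
- how much target is there at the end, in percent of the starting material charged: alder
- how much target is there at the end, in percent of the starting material charged: maple
- how much target is there at the end, in percent of the starting material charged: birch

The choice is how to charge the next flask. The reagent charged is 110 % of the starting material charged, and this ratio is the reagent budget. If each target takes one reagent, then target, reagent spent elsewhere and reagent left add up to the budget, all as fractions of the starting material charged. Any reagent spent elsewhere beyond the cushion lowers the ceiling on target point for point. The crossing lies there: beyond it, reagent takes over from starting material as the limiting reagent.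

The red run's last readings of target and starting material add up to 103 %, so starting material shows no other exit within the scatter. Reagent is not read, so its other uses stay open. Red, with twice the second substrate of grey, still holds 34 % of starting material at 30.0 min, against 26 % in grey at the same time. Second substrate thus seems to hold catalyst. If what it holds also spends reagent, the cushion pays. Maple opens with no starting material in the flask, so second substrate meets the catalyst unopposed at the start. The reckoning here therefore keeps starting material in the flask from the start and expects maple to lose target, though the readings give no figure for the loss.

The forecast names birch as the leader, with 86 % there, and holds the fed flasks level at 78 % and 78 %: “Both feeds are nearly symmetric”. On this point the reckoning here differs.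

The flasks give 80.9 % in alder, 69.9 % in maple and 83.1 % in birch, so birch leads, and maple stands 8.1 percentage points below the forecast.

    starting material + free catalyst ⇌ catalyst intermediate A (K = 3.70 M⁻¹, k = 460 M⁻¹ min⁻¹)
    second substrate + target ⇌ idle adduct, settled at all times (K = 59.0 M⁻¹)
    reagent + catalyst intermediate A → free catalyst + target (k = 440 M⁻¹ min⁻¹)
    free catalyst + impurity → spent catalyst (k = 1.70 × 10⁵ M⁻¹ min⁻¹)
    2 second substrate → homo dimer (k = 0.0130 M⁻¹ min⁻¹)
    reagent + catalyst intermediate B → free catalyst + second product (k = 90.0 M⁻¹ min⁻¹)
    second substrate + free catalyst ⇌ catalyst intermediate B (K = 2.90 M⁻¹, k = 43.0 M⁻¹ min⁻¹)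

Maple at 80.0 min holds 0.135 M of second product, which is 33.7 % of the starting material charged, against a cushion of 10.0 %. The budget then leaves 76.3 % for target and unused reagent, and maple shows 69.9 % of target with reagent worth 6.42 % of the charge; at 800 min it stands at 75.5 % with reagent at 0 %.

A neighbour of maple charged with 0.26 M of reagent has a budget of 65.0 %, below the starting material charged, and that is its ceiling before any reagent goes elsewhere. Computed, it ends with 41.3 % of target, with second product at 22.2 % of the charge and 2.30 % of its reagent left.

(All runs are simulated on assumed constants, noise included.)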